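**Retrosynthetic overview**

- The target is unmasked last from (S)-6,8-bis[2-(benzyloxy)benzyl]-5,7-dimethoxyflavanone with BCl3. The C5 methyl ether is chelated to the C4 carbonyl and is cleaved together with both benzyl ethers, while the unchelated C7 methyl ether should stay.
- Ring C, the only ring built, is closed by forming C4–C4a through Friedel–Crafts cycloacylation of an (S)-3-aryloxy-3-phenylpropanoic acid. The strategy rests on ring A of that acid: it already carries O1, the C5 and C7 methoxy groups and the C6 and C8 benzyl groups, so C4a is its only C–H, ortho to O1 and to the C5 oxygen and para to the C7 oxygen.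
- The C2–O1 bond comes from Mitsunobu inversion of ethyl (R)-3-hydroxy-3-phenylpropanoate with the pentasubstituted phenol, which sets C2 as S before ring closure.
- The two Ar–CH2–Ar bonds come from aryl Grignard addition to an aldehyde followed by ionic deoxygenation, run twice on 4-hydroxy-2,6-dimethoxybenzaldehyde, the second aldehyde being introduced by Vilsmeier formylation. Ring A, the C2 phenyl ring and both hydroxybenzyl rings are bought.

Key step: step 11

Remark on the chemistry: the magnesium alkoxides (steps 3 and 6), the lithium carboxylate (step 10) and the aryloxyboron species (step 12) are only protonated or hydrolysed in the work-up of the same step and are treated as the work-up form of the product, not as separate intermediates.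

**Route**

Step 1
Reactants: 1 4-hydroxy-2,6-dimethoxybenzaldehyde
Product: 2 4-(allyloxy)-2,6-dimethoxybenzaldehyde
Conditions: allyl bromide, K2CO3, DMF, rt
Reagents that add atoms: allyl bromide, C=CCBr
Why: Williamson etherification of an acidic para-formyl phenol; the allyl ether should survive Grignard reagents, Et3SiH/CF3CO2H and POCl3/DMF and can later be removed without touching benzyl ethers.

Step 2
Reactants: 3 1-(benzyloxy)-2-bromobenzene
Product: 4 [2-(benzyloxy)phenyl]magnesium bromide (THF solution, titrated, used in steps 3 and 6)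
Conditions: Mg turnings, I2 (cat.), THF, 25 → 50 °C
Reagents that add atoms: magnesium, [Mg]
Why: Grignard formation by magnesium insertion into the aryl C–Br bond, to which the ortho benzyl ether is inert.

Step 3
Reactants: 2 4-(allyloxy)-2,6-dimethoxybenzaldehyde; 4 [2-(benzyloxy)phenyl]magnesium bromide
Product: 5 (RS)-[4-(allyloxy)-2,6-dimethoxyphenyl][2-(benzyloxy)phenyl]methanol
Conditions: THF, 0 °C → rt; then sat. aq NH4Cl
Reagents that add atoms: none
Why: Grignard 1,2-addition to a non-enolisable aldehyde; the carbinol centre forms without control (racemic), which does not matter because step 4 removes it.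

Step 4
Reactants: 5 (RS)-[4-(allyloxy)-2,6-dimethoxyphenyl][2-(benzyloxy)phenyl]methanol
Product: 6 5-(allyloxy)-2-[2-(benzyloxy)benzyl]-1,3-dimethoxybenzene
Conditions: Et3SiH (excess), CF3CO2H, CH2Cl2, –20 → 0 °C
Reagents that add atoms: none
Why: Ionic hydrogenation: acid ionises the diarylmethanol to a cation stabilised by three ortho/para alkoxy groups, and excess silane should capture it by hydride transfer faster than it can alkylate a second arene.

Step 5
Reactants: 6 5-(allyloxy)-2-[2-(benzyloxy)benzyl]-1,3-dimethoxybenzene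
Product: 8 6-(allyloxy)-3-[2-(benzyloxy)benzyl]-2,4-dimethoxybenzaldehyde, via iminium salt 7 (not isolated)
Conditions: POCl3, DMF, 0 → 40 °C; then aq NaOAc, rt
Reagents that add atoms: N,N-dimethylformamide, CN(C)C=O; water, O
Why: Vilsmeier–Haack formylation of a 1,3,5-trioxygenated arene; the two free ring A positions are equivalent by symmetry, so only one aldehyde can form, and the anisole-like benzyloxyphenyl ring is far less nucleophilic.

Step 6
Reactants: 8 6-(allyloxy)-3-[2-(benzyloxy)benzyl]-2,4-dimethoxybenzaldehyde; 4 [2-(benzyloxy)phenyl]magnesium bromide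
Product: 9 (RS)-{6-(allyloxy)-3-[2-(benzyloxy)benzyl]-2,4-dimethoxyphenyl}[2-(benzyloxy)phenyl]methanol
Conditions: THF, 0 °C → rt; then sat. aq NH4Cl
Reagents that add atoms: none
Why: Grignard 1,2-addition as in step 3, assisted by the flanking alkoxy groups; the racemic carbinol centre is removed in step 7.

Step 7
Reactants: 9 (RS)-{6-(allyloxy)-3-[2-(benzyloxy)benzyl]-2,4-dimethoxyphenyl}[2-(benzyloxy)phenyl]methanol
Product: 10 1-(allyloxy)-2,4-bis[2-(benzyloxy)benzyl]-3,5-dimethoxybenzene
Conditions: Et3SiH (excess), CF3CO2H, CH2Cl2, –20 → 0 °C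
Reagents that add atoms: none
Why: Ionic hydrogenation as in step 4; the cation is again flanked by two ortho and one para oxygen, and ring A now has only one free position left to compete with hydride capture.

Step 8
Reactants: 10 1-(allyloxy)-2,4-bis[2-(benzyloxy)benzyl]-3,5-dimethoxybenzene
Product: 11 2,4-bis[2-(benzyloxy)benzyl]-3,5-dimethoxyphenol
Conditions: Pd(PPh3)4 (cat.), morpholine, THF, rt
Reagents that add atoms: none
Why: Tsuji–Trost deallylation: zerovalent palladium ionises the aryl allyl ether to a π-allyl complex that morpholine intercepts, leaving benzyl and methyl ethers untouched.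

Step 9
Reactants: 11 2,4-bis[2-(benzyloxy)benzyl]-3,5-dimethoxyphenol; 12 ethyl (R)-3-hydroxy-3-phenylpropanoate
Product: 14 ethyl (S)-3-{2,4-bis[2-(benzyloxy)benzyl]-3,5-dimethoxyphenoxy}-3-phenylpropanoate, via alkoxyphosphonium salt 13 (not isolated)
Conditions: PPh3, DIAD (added slowly), toluene, 0 °C → rt
Reagents that add atoms: none
Why: Mitsunobu etherification: the secondary benzylic alcohol is activated as its alkoxyphosphonium ion and displaced by the mono-ortho-substituted phenoxide in an SN2 step, so the R carbinol is inverted to the S aryl ether that becomes C2.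

Step 10
Reactants: 14 ethyl (S)-3-{2,4-bis[2-(benzyloxy)benzyl]-3,5-dimethoxyphenoxy}-3-phenylpropanoate
Product: 15 (S)-3-{2,4-bis[2-(benzyloxy)benzyl]-3,5-dimethoxyphenoxy}-3-phenylpropanoic acid
Conditions: LiOH, THF/MeOH/H2O, 0 °C → rt; then 1 M HCl to pH 3
Reagents that add atoms: lithium hydroxide, [Li+].[OH-]
Why: Ester saponification; hydroxide attack at the ester carbonyl at low temperature should outrun α-deprotonation and loss of the electron-rich aryloxide, and the stereocentre is not α to the carbonyl.

Step 11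
Reactants: 15 (S)-3-{2,4-bis[2-(benzyloxy)benzyl]-3,5-dimethoxyphenoxy}-3-phenylpropanoic acid
Product: 17 (S)-6,8-bis[2-(benzyloxy)benzyl]-5,7-dimethoxy-2-phenylchroman-4-one, via mixed anhydride 16 (not isolated)
Conditions: (CF3CO)2O (1.5 equiv), CH2Cl2, 0 °C → rt
Reagents that add atoms: none
Why: The anhydride converts the acid into the acyl trifluoroacetate 16, whose acylium-like carbon is attacked by C4a to give a Wheland intermediate that loses a proton and restores ring A; this is an intramolecular Friedel–Crafts acylation, the closest known reaction type being the cycloacylation of 3-aryloxy-3-arylpropanoic acids to flavanones. Ring C closes as a six-membered ring by 6-exo-trig attack of the arene carbon on the acyl carbon, forming C4–C4a. No stereocentre is created; C2, set in step 9, is not α to the new ketone and should pass unchanged as long as the benzylic C2–O1 bond is not ionised. Site selectivity is required and is secured by the substrate, because C4a is the only hydrogen-bearing carbon of ring A and is ortho to O1, ortho to the C5 oxygen and para to the C7 oxygen, whereas the anisole-like benzyloxyphenyl rings could only close rings of nine or more members. Activation without a Lewis acid should spare the benzyl ethers and avoid β-elimination of the aryloxide, and the small excess of anhydride limits competing trifluoroacetylation of C4a.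

Step 12
Reactants: 17 (S)-6,8-bis[2-(benzyloxy)benzyl]-5,7-dimethoxy-2-phenylchroman-4-one
Product: 18 7-methoxydichamanetin, (S)-5-hydroxy-6,8-bis(2-hydroxybenzyl)-7-methoxy-2-phenylchroman-4-one
Conditions: BCl3 (excess), C6HMe5, CH2Cl2, –78 → 0 °C; then H2O
Reagents that add atoms: none
Why: Lewis-acid ether cleavage: BCl3 removes the aryl benzyl ethers at low temperature with pentamethylbenzene trapping the benzyl cations, and on warming boron chelated between the C4 carbonyl and the C5 oxygen directs demethylation to C5 only, the unchelated C7 methyl ether being expected to persist.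

**Compound list**

1 | 4-hydroxy-2,6-dimethoxybenzaldehyde | COc1cc(O)cc(OC)c1C=O | starting material
2 | 4-(allyloxy)-2,6-dimethoxybenzaldehyde | C=CCOc1cc(OC)c(C=O)c(OC)c1 | intermediate
3 | 1-(benzyloxy)-2-bromobenzene | Brc1ccccc1OCc1ccccc1 | starting material
4 | [2-(benzyloxy)phenyl]magnesium bromide | Br[Mg]c1ccccc1OCc1ccccc1 | intermediate
5 | (RS)-[4-(allyloxy)-2,6-dimethoxyphenyl][2-(benzyloxy)phenyl]methanol (racemic) | C=CCOc1cc(OC)c(C(O)c2ccccc2OCc2ccccc2)c(OC)c1 | intermediate
6 | 5-(allyloxy)-2-[2-(benzyloxy)benzyl]-1,3-dimethoxybenzene | C=CCOc1cc(OC)c(Cc2ccccc2OCc2ccccc2)c(OC)c1 | intermediate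
7 | N-({6-(allyloxy)-3-[2-(benzyloxy)benzyl]-2,4-dimethoxyphenyl}methylidene)-N-methylmethanaminium dichlorophosphate (not isolated) | C=CCOc1cc(OC)c(Cc2ccccc2OCc2ccccc2)c(OC)c1C=[N+](C)C.[O-]P(=O)(Cl)Cl | intermediate
8 | 6-(allyloxy)-3-[2-(benzyloxy)benzyl]-2,4-dimethoxybenzaldehyde | C=CCOc1cc(OC)c(Cc2ccccc2OCc2ccccc2)c(OC)c1C=O | intermediate
9 | (RS)-{6-(allyloxy)-3-[2-(benzyloxy)benzyl]-2,4-dimethoxyphenyl}[2-(benzyloxy)phenyl]methanol (racemic) | C=CCOc1cc(OC)c(Cc2ccccc2OCc2ccccc2)c(OC)c1C(O)c1ccccc1OCc1ccccc1 | intermediate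
10 | 1-(allyloxy)-2,4-bis[2-(benzyloxy)benzyl]-3,5-dimethoxybenzene | C=CCOc1cc(OC)c(Cc2ccccc2OCc2ccccc2)c(OC)c1Cc1ccccc1OCc1ccccc1 | intermediate
11 | 2,4-bis[2-(benzyloxy)benzyl]-3,5-dimethoxyphenol | Oc1cc(OC)c(Cc2ccccc2OCc2ccccc2)c(OC)c1Cc1ccccc1OCc1ccccc1 | intermediate
12 | ethyl (R)-3-hydroxy-3-phenylpropanoate | CCOC(=O)C[C@@H](O)c1ccccc1 | starting material
13 | (R)-(3-ethoxy-3-oxo-1-phenylpropoxy)triphenylphosphonium 2,4-bis[2-(benzyloxy)benzyl]-3,5-dimethoxyphenolate (not isolated) | CCOC(=O)C[C@@H](O[P+](c1ccccc1)(c1ccccc1)c1ccccc1)c1ccccc1.[O-]c1cc(OC)c(Cc2ccccc2OCc2ccccc2)c(OC)c1Cc1ccccc1OCc1ccccc1 | intermediate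
14 | ethyl (S)-3-{2,4-bis[2-(benzyloxy)benzyl]-3,5-dimethoxyphenoxy}-3-phenylpropanoate | CCOC(=O)C[C@H](Oc1cc(OC)c(Cc2ccccc2OCc2ccccc2)c(OC)c1Cc1ccccc1OCc1ccccc1)c1ccccc1 | intermediate
15 | (S)-3-{2,4-bis[2-(benzyloxy)benzyl]-3,5-dimethoxyphenoxy}-3-phenylpropanoic acid | OC(=O)C[C@H](Oc1cc(OC)c(Cc2ccccc2OCc2ccccc2)c(OC)c1Cc1ccccc1OCc1ccccc1)c1ccccc1 | intermediate
16 | (S)-3-{2,4-bis[2-(benzyloxy)benzyl]-3,5-dimethoxyphenoxy}-3-phenylpropanoic trifluoroacetic anhydride (not isolated) | O=C(C[C@H](Oc1cc(OC)c(Cc2ccccc2OCc2ccccc2)c(OC)c1Cc1ccccc1OCc1ccccc1)c1ccccc1)OC(=O)C(F)(F)F | intermediate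
17 | (S)-6,8-bis[2-(benzyloxy)benzyl]-5,7-dimethoxy-2-phenylchroman-4-one | COc1c(Cc2ccccc2OCc2ccccc2)c(OC)c2c(c1Cc1ccccc1OCc1ccccc1)O[C@H](c1ccccc1)CC2=O | intermediate
18 | 7-methoxydichamanetin, (S)-5-hydroxy-6,8-bis(2-hydroxybenzyl)-7-methoxy-2-phenylchroman-4-one | COc1c(Cc2ccccc2O)c(O)c2c(c1Cc1ccccc1O)O[C@H](c1ccccc1)CC2=O | target

**Step count**

Total step count: 12. Longest linear sequence: 11 steps (steps 1 and 3–12 from compound 1; equally steps 2–12 from compound 3).

**Steps most likely to fail**

Step 9 (Mitsunobu etherification). The activated β-hydroxy ester may dehydrate toward the conjugated ester instead of being displaced, and ionisation of the benzylic alkoxyphosphonium ion may erode the configuration. The fallback sets out from phenol 11 and returns at acid 15, bypassing ester 14. Phenol 11 would be coupled under the same Mitsunobu conditions with commercial (R)-3-chloro-1-phenylpropan-1-ol (ClCC[C@@H](O)c1ccccc1), which has no acidic α-hydrogen. With inversion this should give (S)-1-(3-chloro-1-phenylpropoxy)-2,4-bis[2-(benzyloxy)benzyl]-3,5-dimethoxybenzene F1. Displacement of the primary chloride with KOAc and catalytic NaI in DMF at 80 °C should give (S)-3-{2,4-bis[2-(benzyloxy)benzyl]-3,5-dimethoxyphenoxy}-3-phenylpropyl acetate F2. Methanolysis with K2CO3 in MeOH should free (S)-3-{2,4-bis[2-(benzyloxy)benzyl]-3,5-dimethoxyphenoxy}-3-phenylpropan-1-ol F3. Oxidation of the primary alcohol with catalytic TEMPO and PhI(OAc)2 in MeCN/H2O should then deliver acid 15.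

Step 11 (key cycloacylation). Attack at C4a, which is flanked by two alkoxy groups on a fully substituted ring, may be slow enough for other processes to compete: loss of the aryloxide by β-elimination from the activated acid, trifluoroacetylation of C4a, or acid-induced debenzylation. The fallback sets out from acid 15 and returns at flavanone 17, closing the same C4–C4a bond with reversed polarity. NBS in MeCN at –20 °C should brominate the only ring A C–H to give (S)-3-{2,4-bis[2-(benzyloxy)benzyl]-6-bromo-3,5-dimethoxyphenoxy}-3-phenylpropanoic acid F4. Treatment with 2.2 equiv n-BuLi in THF at –100 → –78 °C should deprotonate the acid and effect bromine–lithium exchange. The aryllithium then adds to the lithium carboxylate (Parham cycloacylation), and aqueous work-up should release 17.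

Step 12 (global deprotection with BCl3). Demethylation may also reach the twisted, doubly flanked C7 methyl ether or stop short at C5. Liberated benzyl cations may C-alkylate the phenolic rings, and Lewis-acid opening of ring C would erode C2. The fallback sets out from 17 and ends at target 18, separating the two deprotections. Hydrogenolysis (H2, 10% Pd/C, EtOAc, rt, monitored to avoid over-reduction) should remove both benzyl ethers and give (S)-6,8-bis(2-hydroxybenzyl)-5,7-dimethoxy-2-phenylchroman-4-one F5. MgI2 etherate in toluene/Et2O at 50 °C, a reagent that cleaves only methyl ethers chelated to an ortho carbonyl, should then demethylate C5 alone and give 18.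

**Further compounds**

F1 | step 9 | (S)-1-(3-chloro-1-phenylpropoxy)-2,4-bis[2-(benzyloxy)benzyl]-3,5-dimethoxybenzene | ClCC[C@H](Oc1cc(OC)c(Cc2ccccc2OCc2ccccc2)c(OC)c1Cc1ccccc1OCc1ccccc1)c1ccccc1
F2 | step 9 | (S)-3-{2,4-bis[2-(benzyloxy)benzyl]-3,5-dimethoxyphenoxy}-3-phenylpropyl acetate | CC(=O)OCC[C@H](Oc1cc(OC)c(Cc2ccccc2OCc2ccccc2)c(OC)c1Cc1ccccc1OCc1ccccc1)c1ccccc1
F3 | step 9 | (S)-3-{2,4-bis[2-(benzyloxy)benzyl]-3,5-dimethoxyphenoxy}-3-phenylpropan-1-ol | OCC[C@H](Oc1cc(OC)c(Cc2ccccc2OCc2ccccc2)c(OC)c1Cc1ccccc1OCc1ccccc1)c1ccccc1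
F4 | step 11 | (S)-3-{2,4-bis[2-(benzyloxy)benzyl]-6-bromo-3,5-dimethoxyphenoxy}-3-phenylpropanoic acid | OC(=O)C[C@H](Oc1c(Br)c(OC)c(Cc2ccccc2OCc2ccccc2)c(OC)c1Cc1ccccc1OCc1ccccc1)c1ccccc1
F5 | step 12 | (S)-6,8-bis(2-hydroxybenzyl)-5,7-dimethoxy-2-phenylchroman-4-one | COc1c(Cc2ccccc2O)c(OC)c2c(c1Cc1ccccc1O)O[C@H](c1ccccc1)CC2=O
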